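**Retrosynthetic overview**
1. The last step is hydrogenolysis of two ring B benzyl ethers. Rings A and B are bought as arenes, so ring C is the only ring built, and it is closed late.
2. Ring C is closed at O1–C2 by an intramolecular Mitsunobu etherification, with inversion at C2, of a 2'-hydroxy-α-methoxy-β-hydroxy-dihydrochalcone.
3. The C4–C4a bond comes from the ortho-lithiated MOM ether of 3,4,5-trimethoxyphenol and a Weinreb amide.
4. The C2–C3 bond (key step) comes from an Evans syn glycolate aldol. The boron enolate of (R)-4-benzyl-3-(methoxyacetyl)oxazolidin-2-one adds to 3,5-bis(benzyloxy)-4-methoxybenzaldehyde. This sets both stereocentres and brings in the 3-OMe.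
5. The aldehyde comes from methyl gallate by 4-O-methylation, benzylation, reduction and oxidation.

Assumption: the SMILES is read as the (2R,3R), 2,3-trans 3-O-methyl dihydroflavonol; n-Bu2BOTf, MOMCl and (R)-4-benzyloxazolidin-2-one are taken as catalogue items.

**Step 1**
Reactants: 1 methyl gallate (methyl 3,4,5-trihydroxybenzoate)
Product: 2 methyl 3,5-dihydroxy-4-methoxybenzoate
Conditions: MeI (1.05 equiv), KHCO3 (1.5 equiv), DMF, N2, 30 °C, 24 h
Reagents that add atoms: iodomethane CI
Why: Williamson O-methylation in which the 4-OH, para to the ester and the most acidic phenol, is the only one appreciably ionised by the weak base, so one equivalent of MeI caps it selectively and over-methylated material is removed by crystallisation or chromatography.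

**Step 2**
Reactants: 2 methyl 3,5-dihydroxy-4-methoxybenzoate
Product: 3 methyl 3,5-bis(benzyloxy)-4-methoxybenzoate
Conditions: BnBr (2.3 equiv), K2CO3 (3 equiv), DMF, 60 °C
Reagents that add atoms: benzyl bromide BrCc1ccccc1
Why: Williamson ether synthesis on two equivalent phenols, installing benzyl groups that survive hydride, boron enolate, organolithium, dilute acid and Mitsunobu conditions and leave by neutral hydrogenolysis at the end.

**Step 3**
Reactants: 3 methyl 3,5-bis(benzyloxy)-4-methoxybenzoate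
Product: 4 [3,5-bis(benzyloxy)-4-methoxyphenyl]methanol
Conditions: LiAlH4 (1.0 equiv), THF, 0 °C to rt; H2O/aq NaOH work-up
Reagents that add atoms: none
Why: Hydride reduction of an ester to the primary benzylic alcohol, to which aryl benzyl and methyl ethers are inert.

**Step 4**
Reactants: 4 [3,5-bis(benzyloxy)-4-methoxyphenyl]methanol
Product: 5 3,5-bis(benzyloxy)-4-methoxybenzaldehyde
Conditions: activated MnO2 (10 equiv), CH2Cl2, rt
Reagents that add atoms: none
Why: Chemoselective heterogeneous oxidation of a benzylic alcohol that stops cleanly at the aldehyde.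

**Step 5**
Reactants: 6 (4R)-4-benzyl-1,3-oxazolidin-2-one; 7 methoxyacetyl chloride
Product: 9 (4R)-4-benzyl-3-(methoxyacetyl)-1,3-oxazolidin-2-one, via lithium oxazolidinonide 8 (not isolated)
Conditions: n-BuLi (1.0 equiv), THF, −78 °C; then 7 (1.1 equiv), −78 to 0 °C
Reagents that add atoms: none
Why: N-acylation of the lithiated Evans auxiliary by an acid chloride, which leaves the auxiliary stereocentre untouched.

**Step 6**
Reactants: 9 (4R)-4-benzyl-3-(methoxyacetyl)-1,3-oxazolidin-2-one; 5 3,5-bis(benzyloxy)-4-methoxybenzaldehyde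
Product: 12 (4R)-4-benzyl-3-{(2R,3S)-3-[3,5-bis(benzyloxy)-4-methoxyphenyl]-3-hydroxy-2-methoxypropanoyl}-1,3-oxazolidin-2-one, via Z-dibutylboron enolate 10 (not isolated), via dibutylboron aldolate 11 (not isolated)
Conditions: n-Bu2BOTf (1.15 equiv), Et3N (1.3 equiv), CH2Cl2, −78 to 0 °C; 5, −78 to 0 °C; pH 7 KH2PO4/Na2HPO4 buffer, MeOH, 30% H2O2, 0 °C
Reagents that add atoms: none
Why: Evans syn glycolate aldol, in which the Z boron enolate reacts through a Zimmerman–Traxler chair on the face away from the auxiliary benzyl group, so the (R)-auxiliary sets the future C3 as R and the carbinol carbon as S (syn, typically above 95:5 dr).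

**Step 7**
Reactants: 12 the syn aldol imide
Product: 13 (2R,3S)-3-[3,5-bis(benzyloxy)-4-methoxyphenyl]-3-hydroxy-N,2-dimethoxy-N-methylpropanamide
Conditions: MeNHOMe·HCl (3 equiv), AlMe3 (3 equiv), CH2Cl2, −10 °C to rt; cold 1 M aq HCl work-up
Reagents that add atoms: N,O-dimethylhydroxylamine hydrochloride CNOC.Cl
Why: AlMe3-mediated Weinreb aminolysis of the imide, assisted by the free β-hydroxyl, which cleaves the exocyclic acyl group without epimerisation or retro-aldol and returns the auxiliary.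

**Step 8**
Reactants: 13 the β-hydroxy Weinreb amide
Product: 14 (2R,3S)-3-[3,5-bis(benzyloxy)-4-methoxyphenyl]-N,2-dimethoxy-N-methyl-3-(triethylsilyloxy)propanamide
Conditions: TESCl (1.3 equiv), imidazole (2.5 equiv), DMF, 0 °C to rt
Reagents that add atoms: chlorotriethylsilane CC[Si](Cl)(CC)CC
Why: Silyl ether protection of the only free hydroxyl, which prevents alkoxide formation and retro-aldol in the organolithium step, with a small and acid-labile group.

**Step 9**
Reactants: 15 3,4,5-trimethoxyphenol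
Product: 16 1,2,3-trimethoxy-5-(methoxymethoxy)benzene
Conditions: MOMCl (1.3 equiv), i-Pr2NEt (1.6 equiv), CH2Cl2, 0 °C to rt
Reagents that add atoms: chloromethyl methyl ether COCCl
Why: O-alkylation of the phenol to a MOM acetal, which is base-stable, orthogonal to benzyl ethers and a strong director of lithiation.

**Step 10**
Reactants: 16 1,2,3-trimethoxy-5-(methoxymethoxy)benzene; 14 the TES-protected Weinreb amide
Product: 19 (2R,3S)-3-[3,5-bis(benzyloxy)-4-methoxyphenyl]-2-methoxy-1-[2,3,4-trimethoxy-6-(methoxymethoxy)phenyl]-3-(triethylsilyloxy)propan-1-one, via aryllithium 17 (not isolated), via lithium hemiaminal chelate 18 (not isolated)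
Conditions: 16 (1.6 equiv), n-BuLi (1.5 equiv), THF, 0 °C, 1 h; 14 (1.0 equiv), −78 to −30 °C; AcOH/THF quench at −78 °C
Reagents that add atoms: none
Why: Directed ortho-metalation followed by Weinreb ketone synthesis, where the two ring hydrogens of 16 are equivalent and each lies between OMOM and OMe, so one aryllithium forms and adds only once because chelate 18 holds until the cold acidic quench, leaving both stereocentres untouched.

**Step 11**
Reactants: 19 the protected ketone
Product: 20 (2R,3S)-3-[3,5-bis(benzyloxy)-4-methoxyphenyl]-3-hydroxy-1-(6-hydroxy-2,3,4-trimethoxyphenyl)-2-methoxypropan-1-one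
Conditions: 3 M aq HCl–THF (1:4), 35 °C; aq NaHCO3 work-up
Reagents that add atoms: none
Why: Acid hydrolysis of an acetal and a silyl ether, in which the TES ether and the MOM ether ortho to the ketone are both very acid-labile, so dilute HCl in a non-nucleophilic co-solvent frees both hydroxyls while benzyl ethers, methyl ethers and both stereocentres persist.

**Step 12**
Reactants: 20 the 2'-hydroxy-β-hydroxy ketone
Product: 22 (2R,3R)-2-[3,5-bis(benzyloxy)-4-methoxyphenyl]-3,5,6,7-tetramethoxy-2,3-dihydro-4H-chromen-4-one, via alkoxyphosphonium phenoxide 21 (not isolated)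
Conditions: PPh3 (1.5 equiv), DIAD (1.5 equiv), THF (0.02 M), 0 °C to rt
Reagents that add atoms: none
Why: Intramolecular Mitsunobu etherification, in which the only alcohol is activated and displaced by the ortho-acyl phenoxide in a 6-exo-tet SN2 with inversion, turning the S carbinol into C2 (R) next to the untouched C3 (R) and giving the 2,3-trans diequatorial ring C that is also the more stable isomer.

**Step 13**
Reactants: 22 the dibenzyl-protected flavanonol methyl ether
Product: 23 (2R,3R)-2-(3,5-dihydroxy-4-methoxyphenyl)-3,5,6,7-tetramethoxy-2,3-dihydro-4H-chromen-4-one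
Conditions: H2 (1 atm), Pd/C (10 wt % Pd), EtOAc–MeOH (1:1), rt
Reagents that add atoms: none
Why: Catalytic hydrogenolysis of the two aryl benzyl ethers under neutral conditions, which avoids enolisation at C3 and ring opening at C2 and leaves the electron-rich aryl ketone and the cyclic benzylic ether intact at 1 atm.

**Compound list**
1 | methyl gallate (methyl 3,4,5-trihydroxybenzoate) | COC(=O)c1cc(O)c(O)c(O)c1 | starting material
2 | methyl 3,5-dihydroxy-4-methoxybenzoate | COC(=O)c1cc(O)c(OC)c(O)c1 | intermediate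
3 | methyl 3,5-bis(benzyloxy)-4-methoxybenzoate | COC(=O)c1cc(OCc2ccccc2)c(OC)c(OCc2ccccc2)c1 | intermediate
4 | [3,5-bis(benzyloxy)-4-methoxyphenyl]methanol | OCc1cc(OCc2ccccc2)c(OC)c(OCc2ccccc2)c1 | intermediate
5 | 3,5-bis(benzyloxy)-4-methoxybenzaldehyde | O=Cc1cc(OCc2ccccc2)c(OC)c(OCc2ccccc2)c1 | intermediate
6 | (4R)-4-benzyl-1,3-oxazolidin-2-one | O=C1N[C@H](Cc2ccccc2)CO1 | starting material
7 | methoxyacetyl chloride | COCC(=O)Cl | starting material
8 | lithium (4R)-4-benzyl-2-oxo-1,3-oxazolidin-3-ide, formed in the flask | [Li]N1[C@H](Cc2ccccc2)COC1=O | intermediate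
9 | (4R)-4-benzyl-3-(methoxyacetyl)-1,3-oxazolidin-2-one | COCC(=O)N1[C@H](Cc2ccccc2)COC1=O | intermediate
10 | (Z)-dibutylboron enolate of 9, formed in the flask | CO/C=C(\OB(CCCC)CCCC)N1[C@H](Cc2ccccc2)COC1=O | intermediate
11 | dibutylboron aldolate of 12, formed in the flask | O=C1OC[C@@H](Cc2ccccc2)N1C(=O)[C@H](OC)[C@@H](OB(CCCC)CCCC)c1cc(OCc2ccccc2)c(OC)c(OCc2ccccc2)c1 | intermediate
12 | (4R)-4-benzyl-3-{(2R,3S)-3-[3,5-bis(benzyloxy)-4-methoxyphenyl]-3-hydroxy-2-methoxypropanoyl}-1,3-oxazolidin-2-one | O=C1OC[C@@H](Cc2ccccc2)N1C(=O)[C@H](OC)[C@@H](O)c1cc(OCc2ccccc2)c(OC)c(OCc2ccccc2)c1 | intermediate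
13 | (2R,3S)-3-[3,5-bis(benzyloxy)-4-methoxyphenyl]-3-hydroxy-N,2-dimethoxy-N-methylpropanamide | CON(C)C(=O)[C@H](OC)[C@@H](O)c1cc(OCc2ccccc2)c(OC)c(OCc2ccccc2)c1 | intermediate
14 | (2R,3S)-3-[3,5-bis(benzyloxy)-4-methoxyphenyl]-N,2-dimethoxy-N-methyl-3-(triethylsilyloxy)propanamide | CON(C)C(=O)[C@H](OC)[C@@H](O[Si](CC)(CC)CC)c1cc(OCc2ccccc2)c(OC)c(OCc2ccccc2)c1 | intermediate
15 | 3,4,5-trimethoxyphenol | COc1cc(O)cc(OC)c1OC | starting material
16 | 1,2,3-trimethoxy-5-(methoxymethoxy)benzene | COCOc1cc(OC)c(OC)c(OC)c1 | intermediate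
17 | [2,3,4-trimethoxy-6-(methoxymethoxy)phenyl]lithium, formed in the flask | [Li]c1c(OCOC)cc(OC)c(OC)c1OC | intermediate
18 | lithium hemiaminal chelate from 17 and 14 (hemiaminal carbon not defined), formed in the flask | COCOc1cc(OC)c(OC)c(OC)c1C(O[Li])(N(C)OC)[C@H](OC)[C@@H](O[Si](CC)(CC)CC)c1cc(OCc2ccccc2)c(OC)c(OCc2ccccc2)c1 | intermediate
19 | (2R,3S)-3-[3,5-bis(benzyloxy)-4-methoxyphenyl]-2-methoxy-1-[2,3,4-trimethoxy-6-(methoxymethoxy)phenyl]-3-(triethylsilyloxy)propan-1-one | COCOc1cc(OC)c(OC)c(OC)c1C(=O)[C@H](OC)[C@@H](O[Si](CC)(CC)CC)c1cc(OCc2ccccc2)c(OC)c(OCc2ccccc2)c1 | intermediate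
20 | (2R,3S)-3-[3,5-bis(benzyloxy)-4-methoxyphenyl]-3-hydroxy-1-(6-hydroxy-2,3,4-trimethoxyphenyl)-2-methoxypropan-1-one | COc1cc(O)c(c(OC)c1OC)C(=O)[C@H](OC)[C@@H](O)c1cc(OCc2ccccc2)c(OC)c(OCc2ccccc2)c1 | intermediate
21 | alkoxy(triphenyl)phosphonium phenoxide of 20, formed in the flask | COc1cc([O-])c(c(OC)c1OC)C(=O)[C@H](OC)[C@@H](O[P+](c1ccccc1)(c1ccccc1)c1ccccc1)c1cc(OCc2ccccc2)c(OC)c(OCc2ccccc2)c1 | intermediate
22 | (2R,3R)-2-[3,5-bis(benzyloxy)-4-methoxyphenyl]-3,5,6,7-tetramethoxy-2,3-dihydro-4H-chromen-4-one | COc1cc2c(c(OC)c1OC)C(=O)[C@H](OC)[C@@H](c1cc(OCc3ccccc3)c(OC)c(OCc3ccccc3)c1)O2 | intermediate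
23 | (2R,3R)-2-(3,5-dihydroxy-4-methoxyphenyl)-3,5,6,7-tetramethoxy-2,3-dihydro-4H-chromen-4-one | COc1cc2c(c(OC)c1OC)C(=O)[C@H](OC)[C@@H](c1cc(O)c(OC)c(O)c1)O2 | target

**Step count**
Total step count: 13.
Longest linear sequence: 11 steps (steps 1, 2, 3, 4, 6, 7, 8, 10, 11, 12 and 13, starting from methyl gallate).

**Three steps most likely to fail**

**Step 10, acylation of a doubly ortho-substituted aryllithium by a branched Weinreb amide.**
- Risk: addition may be slow, and the aryllithium may instead deprotonate the α-carbon.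
- Fallback: the C4–C4a bond is made at the aldehyde oxidation level and the ketone is restored by oxidation. It sets out from 14 and comes back at 19.
- Compound 14 is reduced with i-Bu2AlH (THF, −78 °C) to (2R,3S)-3-[3,5-bis(benzyloxy)-4-methoxyphenyl]-2-methoxy-3-(triethylsilyloxy)propanal F1, which is used at once.
- Aryllithium 17, made as in step 10, adds to this smaller and more electrophilic carbonyl at −78 °C. This gives 3-[3,5-bis(benzyloxy)-4-methoxyphenyl]-2-methoxy-1-[2,3,4-trimethoxy-6-(methoxymethoxy)phenyl]-3-(triethylsilyloxy)propan-1-ol F2.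
- F2 is a mixture of C1 epimers in which the two carried centres are unchanged in space.
- Dess–Martin periodinane with NaHCO3 in CH2Cl2 removes the new centre and gives 19.

**Step 11, acid release of phenol and alcohol.**
- Risk: the β-hydroxy ketone may dehydrate, or its benzylic carbinol may ionise, before the MOM group is gone.
- Fallback: the MOM group and the aqueous acid are dropped altogether. It sets out from 15 and 14 and comes back at 20.
- Compound 15 is monobrominated (NBS, 1.0 equiv, CH2Cl2, −20 °C) at one of its two equivalent free positions to give 2-bromo-3,4,5-trimethoxyphenol F3.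
- n-BuLi (1.0 equiv) and then t-BuLi (2.0 equiv) in THF at −78 °C convert F3 into lithium 2-lithio-3,4,5-trimethoxyphenoxide F4.
- F4 is acylated by 14. After a cold AcOH quench this gives (2R,3S)-3-[3,5-bis(benzyloxy)-4-methoxyphenyl]-1-(6-hydroxy-2,3,4-trimethoxyphenyl)-2-methoxy-3-(triethylsilyloxy)propan-1-one F5.
- HF·pyridine in THF–pyridine at 0 °C then removes the TES group under buffered conditions and gives 20.

**Step 12, Mitsunobu ring closure.**
- Risk: the activated β-hydroxy ketone may eliminate to the α-methoxychalcone, which destroys C3, or it may partly ionise at the benzylic carbon.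
- Fallback: the O1–C2 bond is made at the amide stage, where the α-hydrogen is far less acidic, and ring C is closed through C4–C4a instead. It sets out from 13 and 15 and comes back at 22.
- Compound 15 is iodinated (NIS, MeCN, 0 °C) to 2-iodo-3,4,5-trimethoxyphenol F6.
- Intermolecular Mitsunobu etherification of 13 with F6 (PPh3, DIAD, toluene, 0 °C) proceeds with inversion. It gives (2R,3R)-3-[3,5-bis(benzyloxy)-4-methoxyphenyl]-3-(2-iodo-3,4,5-trimethoxyphenoxy)-N,2-dimethoxy-N-methylpropanamide F7.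
- t-BuLi (2.1 equiv, THF, −95 °C) forms the corresponding 2-lithiophenoxy amide F8 by iodine–lithium exchange.
- F8 closes onto its own Weinreb amide (Parham cyclisation) and gives 22 after a cold AcOH quench.

**Further compounds**
F1 | step 10 | (2R,3S)-3-[3,5-bis(benzyloxy)-4-methoxyphenyl]-2-methoxy-3-(triethylsilyloxy)propanal | O=C[C@H](OC)[C@@H](O[Si](CC)(CC)CC)c1cc(OCc2ccccc2)c(OC)c(OCc2ccccc2)c1
F2 | step 10 | 3-[3,5-bis(benzyloxy)-4-methoxyphenyl]-2-methoxy-1-[2,3,4-trimethoxy-6-(methoxymethoxy)phenyl]-3-(triethylsilyloxy)propan-1-ol, C1 epimer mixture | COCOc1cc(OC)c(OC)c(OC)c1C(O)[C@H](OC)[C@@H](O[Si](CC)(CC)CC)c1cc(OCc2ccccc2)c(OC)c(OCc2ccccc2)c1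
F3 | step 11 | 2-bromo-3,4,5-trimethoxyphenol | COc1cc(O)c(Br)c(OC)c1OC
F4 | step 11 | lithium 2-lithio-3,4,5-trimethoxyphenoxide | [Li]Oc1cc(OC)c(OC)c(OC)c1[Li]
F5 | step 11 | (2R,3S)-3-[3,5-bis(benzyloxy)-4-methoxyphenyl]-1-(6-hydroxy-2,3,4-trimethoxyphenyl)-2-methoxy-3-(triethylsilyloxy)propan-1-one | COc1cc(O)c(c(OC)c1OC)C(=O)[C@H](OC)[C@@H](O[Si](CC)(CC)CC)c1cc(OCc2ccccc2)c(OC)c(OCc2ccccc2)c1
F6 | step 12 | 2-iodo-3,4,5-trimethoxyphenol | COc1cc(O)c(I)c(OC)c1OC
F7 | step 12 | (2R,3R)-3-[3,5-bis(benzyloxy)-4-methoxyphenyl]-3-(2-iodo-3,4,5-trimethoxyphenoxy)-N,2-dimethoxy-N-methylpropanamide | CON(C)C(=O)[C@H](OC)[C@H](Oc1cc(OC)c(OC)c(OC)c1I)c1cc(OCc2ccccc2)c(OC)c(OCc2ccccc2)c1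
F8 | step 12 | (2R,3R)-3-[3,5-bis(benzyloxy)-4-methoxyphenyl]-3-(2-lithio-3,4,5-trimethoxyphenoxy)-N,2-dimethoxy-N-methylpropanamide | CON(C)C(=O)[C@H](OC)[C@H](Oc1cc(OC)c(OC)c(OC)c1[Li])c1cc(OCc2ccccc2)c(OC)c(OCc2ccccc2)c1
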